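**Plan**
- **Cuts in ring A''.** After removal of one benzyl ether, ring A'' of the apigenin half is cut at C4a''–C5''. The ether carbon C6'' lies between the hydroxylated carbons C5'' and C7''. The cut therefore turns C5''–C8'' into a 2-aryloxy-3-oxobutanoate chain, with C6'' as the alpha-carbon of a beta-keto ester. The chain hangs from C2 of a 6-aryl-4-pyranone, which is ring C'' with O1'' already bound to C8a''.
- **Further cuts.** These are C6''–C7'' (decarboxylative Claisen condensation), C7''–C8'' (CO2 onto the pyranone methyl group) and O–C6'' (genkwanin 4'-OH plus dimethyl chloromalonate). The pyranone goes back to acetylacetone and methyl 4-(benzyloxy)benzoate.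
- **Forward order.** Ring C'' is made first. Its side chain is extended by one carbon and joined to the genkwanin fragment. Ring A'' closes last onto pyranone C3, and the benzyl ether is then removed.
- **Stereochemistry.** The target has no stereocentre. The methine that becomes C6'' is racemic and epimerisable, and it turns sp2 in the key step.

Key step: step 7

Remark on the chemistry: the 5-OH of the genkwanin half is carried unprotected. Its hydrogen bond to the C4 carbonyl keeps it out of the K2CO3 alkylation. A benzylation after step 1 would hit the acidic malonate methine instead. In steps 6 and 7 the 5-OH only binds extra magnesium.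

**Step 1**
Reactants: 1 genkwanin (5-hydroxy-2-(4-hydroxyphenyl)-7-methoxy-4H-chromen-4-one); 2 dimethyl 2-chloromalonate
Product: 3 dimethyl 2-[4-(5-hydroxy-7-methoxy-4-oxo-4H-chromen-2-yl)phenoxy]malonate
Conditions: 2 (1.05 equiv), K2CO3 (1.5 equiv), DMF, rt → 50 °C
Reagents that add atoms: none
Why: Williamson ether synthesis in which only the unchelated, more acidic 4'-OH is ionised and alkylated, as is routine for making aryloxymalonates from phenols and chloromalonates.

**Step 2**
Reactants: 3 dimethyl aryloxymalonate
Product: 4 potassium 2-[4-(5-hydroxy-7-methoxy-4-oxo-4H-chromen-2-yl)phenoxy]-3-methoxy-3-oxopropanoate (racemic)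
Conditions: KOH (1.0 equiv), MeOH–THF, 0 °C → rt; concentrated, salt triturated with Et2O
Reagents that add atoms: potassium hydroxide, [K+].[OH-]
Why: Selective monosaponification of a symmetrical malonate, in which the first carboxylate shields the second ester, the new methine stereocentre is racemic and of no consequence, and isolation as the salt avoids decarboxylation.

**Step 3**
Reactants: 5 acetylacetone; 6 methyl 4-(benzyloxy)benzoate
Product: 7 1-[4-(benzyloxy)phenyl]hexane-1,3,5-trione (largely enolised)
Conditions: 5 (2.2 equiv), LDA [LiN(iPr)2] (4.4 equiv), THF, −78 → 0 °C; 6 (1.0 equiv), 0 °C → rt; 1 M HCl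
Reagents that add atoms: none
Why: Crossed Claisen condensation of a beta-diketone dianion, which is aroylated at its more reactive terminal carbanion while the second equivalent of dianion takes up the acidic proton of the product.

**Step 4**
Reactants: 7 triketone
Product: 8 2-[4-(benzyloxy)phenyl]-6-methyl-4H-pyran-4-one
Conditions: TFA–CH2Cl2 (1:3), rt
Reagents that add atoms: none
Why: Acid-catalysed cyclodehydration of a 1,3,5-triketone, which can only give this 4-pyranone and uses an acid that aryl benzyl ethers tolerate at room temperature.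

**Step 5**
Reactants: 8 methylpyranone
Product: 9 {6-[4-(benzyloxy)phenyl]-4-oxo-4H-pyran-2-yl}acetic acid
Conditions: LDA (1.2 equiv), THF, −78 °C; cannulated into excess CO2 in THF, −78 °C; cold 1 M HCl to pH 2–3, used without heating
Reagents that add atoms: carbon dioxide, O=C=O
Why: Lateral (vinylogous) deprotonation of the 2-methyl group gives the extended enolate, which is carboxylated at the exocyclic carbon as known for 2-methyl-4-pyranones and 2-methylchromones.

**Step 6**
Reactants: 9 pyranonylacetic acid; 4 potassium methyl aryloxymalonate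
Product: 12 methyl 2-[4-(5-hydroxy-7-methoxy-4-oxo-4H-chromen-2-yl)phenoxy]-4-{6-[4-(benzyloxy)phenyl]-4-oxo-4H-pyran-2-yl}-3-oxobutanoate (racemic), via pyranonylacetyl imidazolide 10 (not isolated), via acylated malonic half-acid 11 (not isolated)
Conditions: 9, CDI (1.05 equiv), THF, rt; added to 4, MgCl2 (3 equiv), Et3N (4 equiv), MeCN, rt → 40 °C; 1 M HCl, 0 °C
Reagents that add atoms: 1,1'-carbonyldiimidazole, O=C(n1ccnc1)n1ccnc1 (its imidazolyl group is found only in 10)
Why: Decarboxylative Claisen condensation (Masamune–Brooks reaction), in which the chelated magnesium enolate of the half-ester is C-acylated under almost neutral conditions that acyl imidazolides with an activated methylene survive, and loss of CO2 leaves a racemic, epimerisable methine.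

**Step 7**
Reactants: 12 pyranonyl beta-keto ester
Product: 13 4'''-O-benzylneocryptomerin (6-{4-(5-hydroxy-7-methoxy-4-oxo-4H-chromen-2-yl)phenoxy}-2-[4-(benzyloxy)phenyl]-5,7-dihydroxy-4H-chromen-4-one)
Conditions: Mg(OMe)2 (5 equiv), MeOH–THF (1:1), reflux; 1 M HCl, 0 °C
Reagents that add atoms: none
Why: Proposed new method: methoxide reversibly deprotonates the C8'' methylene to a magnesium enolate conjugated through pyranone C2=C3 to the ring carbonyl (a 2-alkylidene-2H-pyran-4-olate), so pyranone C3 (future C4a'') is the alpha-carbon of an extended dienolate, adds to the ester carbonyl (future C5'') and expels methoxide, after which loss of the C3 proton and enolisation at C5'' and C7'' give aromatic ring A''. The closest known reactions are the Claisen cyclisations of 3,5,7-triketo esters and of pyranone-masked polyketides to acylphloroglucinols with Mg(OMe)2, and the C–C bond formations of laterally metalated 2-methyl-4-pyranones and 2-methylchromones, whereas acylation at the ring carbon of such an anion is not an established reaction. Ring A'' closes in a favoured 6-(enolexo)-exo-trig mode and no stereocentre is formed, since the racemic methine C6'' becomes sp2. The step needs acylation from C3 although the aryloxy methine is the more acidic site, but that enolate has no strain-free electrophile within reach (only four-membered or bridged rings), so it is a resting state in equilibrium with the reactive tautomer, in which Mg2+ can bridge the C7'' enolate oxygen and the neutral ester carbonyl and activate the latter. The 6''- rather than 8''-aryloxy pattern is fixed because O1'' stays tied up in the intact pyranone, whose anionic form resists opening by methoxide, and aromatisation to the magnesium phenoxide makes the closure irreversible. The excess Mg(OMe)2 is taken up by the 5-OH/4-oxo site of the genkwanin half, which is thereby masked.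

**Step 8**
Reactants: 13 4'''-O-benzylneocryptomerin
Product: 14 neocryptomerin
Conditions: H2 (1 atm), 10% Pd/C, THF–MeOH, rt
Reagents that add atoms: none
Why: Catalytic hydrogenolysis of an aryl benzyl ether, which at atmospheric pressure leaves the flavone C2=C3 bonds, the diaryl ether and the methyl ether untouched.

**Compound list**
1 | genkwanin | COc1cc(O)c2c(=O)cc(-c3ccc(O)cc3)oc2c1 | starting material
2 | dimethyl 2-chloromalonate | COC(=O)C(Cl)C(=O)OC | starting material
3 | dimethyl 2-[4-(5-hydroxy-7-methoxy-4-oxo-4H-chromen-2-yl)phenoxy]malonate | COC(=O)C(Oc1ccc(-c2cc(=O)c3c(O)cc(OC)cc3o2)cc1)C(=O)OC | intermediate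
4 | potassium methyl 2-[4-(5-hydroxy-7-methoxy-4-oxo-4H-chromen-2-yl)phenoxy]malonate (racemic) | COC(=O)C(Oc1ccc(-c2cc(=O)c3c(O)cc(OC)cc3o2)cc1)C(=O)[O-].[K+] | intermediate
5 | acetylacetone | CC(=O)CC(C)=O | starting material
6 | methyl 4-(benzyloxy)benzoate | COC(=O)c1ccc(OCc2ccccc2)cc1 | starting material
7 | 1-[4-(benzyloxy)phenyl]hexane-1,3,5-trione | CC(=O)CC(=O)CC(=O)c1ccc(OCc2ccccc2)cc1 | intermediate
8 | 2-[4-(benzyloxy)phenyl]-6-methyl-4H-pyran-4-one | Cc1cc(=O)cc(-c2ccc(OCc3ccccc3)cc2)o1 | intermediate
9 | {6-[4-(benzyloxy)phenyl]-4-oxo-4H-pyran-2-yl}acetic acid | OC(=O)Cc1cc(=O)cc(-c2ccc(OCc3ccccc3)cc2)o1 | intermediate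
10 | 2-[4-(benzyloxy)phenyl]-6-[2-(1H-imidazol-1-yl)-2-oxoethyl]-4H-pyran-4-one | O=C(Cc1cc(=O)cc(-c2ccc(OCc3ccccc3)cc2)o1)n1ccnc1 | intermediate (not isolated)
11 | 2-[4-(5-hydroxy-7-methoxy-4-oxo-4H-chromen-2-yl)phenoxy]-2-(methoxycarbonyl)-4-{6-[4-(benzyloxy)phenyl]-4-oxo-4H-pyran-2-yl}-3-oxobutanoic acid (racemic, magnesium salt in the flask) | COC(=O)C(Oc1ccc(-c2cc(=O)c3c(O)cc(OC)cc3o2)cc1)(C(=O)O)C(=O)Cc1cc(=O)cc(-c2ccc(OCc3ccccc3)cc2)o1 | intermediate (not isolated)
12 | methyl 2-[4-(5-hydroxy-7-methoxy-4-oxo-4H-chromen-2-yl)phenoxy]-4-{6-[4-(benzyloxy)phenyl]-4-oxo-4H-pyran-2-yl}-3-oxobutanoate (racemic) | COC(=O)C(Oc1ccc(-c2cc(=O)c3c(O)cc(OC)cc3o2)cc1)C(=O)Cc1cc(=O)cc(-c2ccc(OCc3ccccc3)cc2)o1 | intermediate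
13 | 4'''-O-benzylneocryptomerin | COc1cc(O)c2c(=O)cc(-c3ccc(Oc4c(O)cc5oc(-c6ccc(OCc7ccccc7)cc6)cc(=O)c5c4O)cc3)oc2c1 | intermediate
14 | neocryptomerin | COc1cc(O)c2c(=O)cc(-c3ccc(Oc4c(O)cc5oc(-c6ccc(O)cc6)cc(=O)c5c4O)cc3)oc2c1 | target

**Step count:** 8 steps in total. The longest linear sequence is 6 steps (steps 3, 4, 5, 6, 7 and 8).

**Steps most likely to fail**

**Step 7.**
- What may go wrong: the ester may stay buried in the chelated beta-keto ester enolate. Retro-Claisen cleavage by methoxide, or opening of the pyranone ring followed by unselective cyclisation, could then overtake ring closure.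
- Fallback: it uses known chemistry and makes the C6''–O bond on a finished flavone by an Ullmann-type diaryl ether synthesis. It sets out from genkwanin 1, with a partner made from commercial apigenin.
- Apigenin is benzylated at its two unchelated phenols (BnBr, K2CO3, DMF, rt) to 7,4'-di-O-benzylapigenin F1.
- Iodination next to the free 5-OH with benzyltrimethylammonium dichloroiodate and CaCO3 in CH2Cl2–MeOH gives 7,4'-di-O-benzyl-6-iodoapigenin F2.
- Benzylation at O5 under forcing conditions (BnBr, K2CO3, DMF, 80 °C) gives 5,7,4'-tri-O-benzyl-6-iodoapigenin F3.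
- Coupling of F3 with 1 (CuI, picolinic acid, K3PO4, DMSO, 100 °C) uses a protocol designed for hindered partners. It should give 5'',7'',4'''-tri-O-benzylneocryptomerin F4.
- Hydrogenolysis (H2, Pd/C, THF–MeOH) brings the fallback back to the route at 14.

**Step 6.**
- What may go wrong: C-acylation of the hindered, weakly nucleophilic aryloxymalonate enolate may be slow. The imidazolide could then lose its activated methylene proton and decay by self-condensation, or the half-ester could simply decarboxylate.
- Fallback: the carbon chain is built first and the ether is installed afterwards by carbenoid O–H insertion. It sets out from acid 9.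
- The imidazolide 10 of acid 9 is intercepted by the unhindered magnesium enolate of potassium methyl malonate (MgCl2, Et3N, MeCN). This gives methyl 4-{6-[4-(benzyloxy)phenyl]-4-oxo-4H-pyran-2-yl}-3-oxobutanoate F5.
- Regitz diazo transfer at the more acidic C2 methylene (4-acetamidobenzenesulfonyl azide, 1.0 equiv, Et3N, MeCN, 0 °C) gives methyl 2-diazo-4-{6-[4-(benzyloxy)phenyl]-4-oxo-4H-pyran-2-yl}-3-oxobutanoate F6.
- Slow addition of F6 to genkwanin 1 and Rh2(OAc)4 (2 mol %) in 1,2-dichloroethane at 80 °C should insert the carbenoid into the free 4'-OH. The fallback returns to the route at 12.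

**Step 5.**
- What may go wrong: proton exchange between lithiated 8 and the newly formed carboxylate, competing metalation of the ring, or loss of CO2 on acidification.
- Fallback: the extra carbon is introduced before the ring is closed. It sets out from triketone 7.
- The trianion of 7 (LDA, 3.3 equiv, THF, 0 °C) is acylated at the terminal carbanion with dimethyl carbonate. This gives methyl 7-[4-(benzyloxy)phenyl]-3,5,7-trioxoheptanoate F7.
- Cyclodehydration in TFA–CH2Cl2 gives methyl {6-[4-(benzyloxy)phenyl]-4-oxo-4H-pyran-2-yl}acetate F8.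
- Mild hydrolysis (LiOH, THF–H2O, 0 °C, cold acidification) returns to the route at 9.

**Further compounds**
F1 | step 7 | 7,4'-di-O-benzylapigenin | O=c1cc(-c2ccc(OCc3ccccc3)cc2)oc2cc(OCc3ccccc3)cc(O)c12
F2 | step 7 | 7,4'-di-O-benzyl-6-iodoapigenin | O=c1cc(-c2ccc(OCc3ccccc3)cc2)oc2cc(OCc3ccccc3)c(I)c(O)c12
F3 | step 7 | 5,7,4'-tri-O-benzyl-6-iodoapigenin | O=c1cc(-c2ccc(OCc3ccccc3)cc2)oc2cc(OCc3ccccc3)c(I)c(OCc3ccccc3)c12
F4 | step 7 | 5'',7'',4'''-tri-O-benzylneocryptomerin | COc1cc(O)c2c(=O)cc(-c3ccc(Oc4c(OCc5ccccc5)cc5oc(-c6ccc(OCc7ccccc7)cc6)cc(=O)c5c4OCc4ccccc4)cc3)oc2c1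
F5 | step 6 | methyl 4-{6-[4-(benzyloxy)phenyl]-4-oxo-4H-pyran-2-yl}-3-oxobutanoate | COC(=O)CC(=O)Cc1cc(=O)cc(-c2ccc(OCc3ccccc3)cc2)o1
F6 | step 6 | methyl 2-diazo-4-{6-[4-(benzyloxy)phenyl]-4-oxo-4H-pyran-2-yl}-3-oxobutanoate | COC(=O)C(=[N+]=[N-])C(=O)Cc1cc(=O)cc(-c2ccc(OCc3ccccc3)cc2)o1
F7 | step 5 | methyl 7-[4-(benzyloxy)phenyl]-3,5,7-trioxoheptanoate | COC(=O)CC(=O)CC(=O)CC(=O)c1ccc(OCc2ccccc2)cc1
F8 | step 5 | methyl {6-[4-(benzyloxy)phenyl]-4-oxo-4H-pyran-2-yl}acetate | COC(=O)Cc1cc(=O)cc(-c2ccc(OCc3ccccc3)cc2)o1
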